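(The earlier runs and the new flask come from a simulation for an exercise, and the scatter is random.)

Capped ends stand lower in the winter run than in the autumn run, 7 % against 15 % of the charge at 8.00 h.

| flask | first end groups | second end groups | one-sided end groups | remark | time |
|---|---|---|---|---|---|
| autumn | 0.016 M (fed, over 1.5 h) | 1.02 equiv | 2.5 mM | run made earlier |  |
| noon | 0.029 M (fed, over 1.5 h) | 1.02 equiv | 2.5 mM | run made earlier |  |
| winter | 0.045 M (fed, over 1.5 h) | 1.02 equiv | 2.5 mM | run made earlier |  |
| amber | 0.015 M | 1.02 equiv | 2.50 mM | everything together at the start | 15 h |
| red | 0.050 M (fed, over 1.5 h) | 1.02 equiv | 2.50 mM |  | 15 h |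

| run | time / h | links / % | capped ends / % | first end groups / % |
|---|---|---|---|---|
| autumn | 0.667 | 2 | 1 | 40 |
| autumn | 1.33 | 6 | 4 | 78 |
| autumn | 3.00 | 12 | 13 | 75 |
| autumn | 8.00 | 23 | 15 | 57 |
| noon | 2.00 | 15 | 5 | 80 |
| noon | 4.00 | 27 | 8 | 68 |
| noon | 6.00 | 32 | 7 | 61 |
| noon | 8.00 | 37 | 11 | 52 |
| winter | 2.00 | 20 | 8 | 74 |
| winter | 4.00 | 35 | 11 | 60 |
| winter | 6.00 | 45 | 6 | 54 |
| winter | 8.00 | 45 | 7 | 45 |

(scatter of a reading: 1.5 percentage points)

1. which one finishes higher in share of links in all that became links or capped ends ("neither" within 2 percentage points) (amber / red / neither)
2. share of links in all that became links or capped ends, amber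
3. share of links in all that became links or capped ends, red

The autumn and winter runs share their one-sided end groups and differ in first end groups, so I read the tables as fractions of the charge. I take the one-sided end groups as the limiting reagent of a quick capping, so the capped fraction should level off at their charge over the charge of first end groups. That ratio is 15.6 % for autumn and 5.56 % for winter, and the last capped readings of those two runs lie within their scatter of 1.5 percentage points of it.

For amber and red the ratio gives 16.7 % and 5.00 %. This ceiling, the capped fraction that the charge of one-sided end groups allows, is what I carry.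

At equal links, a lower ceiling raises the share. With the last links readings, my reckoning gives 59.5 % for autumn and 89.0 % for winter. Autumn, with 0.016 M of first end groups, stands close to amber with 0.015 M, and winter, with 0.045 M, close to red with 0.050 M, so I expect red higher. But amber gets its first end groups at the start, without a feed, so I commit to the direction and not to a sharper number.

The forecast names red, with 68 % for amber and 91 % for red: “Concentration favours links, so red wins clearly.”

Amber ends at 65.0 % and red at 91.7 %, so red finishes higher.

    first end groups + second end groups → links (k = 0.0830 /M/min)
    first end groups + one-sided end groups → capped ends (k = 0.770 /M/min)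
    second end groups → decomposed reagent (k = 0.00170 /min)

At 15.0 h amber holds 16.6 % capped ends beside 30.9 % links, with 0.141 % of its one-sided end groups left, so its capped fraction matches the ceiling of 16.7 %. The neighbour of amber charged with 0.0010 M of one-sided end groups has a ceiling of 6.67 %, and it ends with 6.66 % capped ends and a share of 83.3 %.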